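All runs were computed for substances that don't exist; scatter was added.

At the first reading, 0.167 h into the cedar run, which is the flask asked about, 22.9% of the starting material stands, and by 0.417 h it is down to half of that.

| flask | starting material | partner | remark | time |
|---|---|---|---|---|
| cedar | 10 mM (fed, over 80 s) | 9.5 mM | the very flask that is asked about, followed so far |  |
| maple | 20 mM (fed, over 80 s) | 9.5 mM | run made earlier |  |
| flask | 10 mM (fed, over 80 s) | 9.50 mM |  | 8.0 h |

cedar run (percent of the starting material charged)

| time / h | target / % | starting material / % |
|---|---|---|
| 0.167 | 33.9 | 22.9 |
| 0.250 | 38.1 | 16.9 |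
| 0.417 | 41.1 | 11.4 |
| 0.667 | 42.7 | 7.7 |
| 1.33 | 40.0 | 3.9 |
| 2.00 | 38.5 | 2.5 |
| 3.00 | 38.0 | 1.6 |

maple run (percent of the starting material charged)

| time / h | target / % | starting material / % |
|---|---|---|
| 0.167 | 23.2 | 30.6 |
| 0.333 | 25.4 | 25.9 |
| 0.667 | 23.3 | 21.1 |
| 1.00 | 22.0 | 18.4 |
| 2.00 | 20.1 | 13.2 |
| 4.00 | 18.5 | 8.6 |
| 8.00 | 18.6 | 5.2 |



Each reading scatters by 0.3 percentage points, as a standard deviation.

1. the best time, 8.0 h at the latest, for target
2. the amount of target, in percent of the starting material charged, at that time
3. earliest time at which at least nineteen twentieths of that best amount are there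
4. latest time at which they still are

A later halving in the cedar run, from 7.7% to 3.9%, takes 0.663 h against the first 0.250 h. I explain that by the charges, which are nearly equal, so I take partner to fall along with starting material. After one halving the rate has lost a factor 2 to less starting material and another 2 to less partner, and the next half-life is 2 times as long.

I therefore carry one number, the slowing constant, which is the rise per hour of one over the share of starting material left:

slowing constant = (1/share at 1.33 h − 1/share at 0.167 h) / time between = 18.3 h⁻¹

half-life at the first reading = 1/(slowing constant × share) = 0.239 h

share left at 8.0 h = 1/(1/first share + slowing constant × time) = 0.677%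

At the first pace the time left would hold 32.8 half-lives, but with the slowing it holds 5.08. After 3.00 h starting material loses 0.92 points, less than the 4.7 points by which target reads below its top. So I expect the best to stay at the early peak, read as 42.7% at 0.667 h. I reckon no window.

The forecast gives 42.9% at 0.7 h, with a window from 0.39 h to 1.13 h, and says “the peak stays the best point”.

The flask gives 42.3% at 0.629 h, and its window runs from 0.324 h to 1.40 h, wider at both ends than forecast.

    starting material ⇌ tautomer (K = 0.600, k = 0.0430 s⁻¹)
    starting material + partner → isomer of the product A (k = 0.190 L mol⁻¹ s⁻¹)
    partner + tautomer → target (k = 0.490 L mol⁻¹ s⁻¹)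
    2 starting material → self-condensation product (k = 0.0230 L mol⁻¹ s⁻¹)
    target ⇌ isomer of the product B (K = 0.500, k = 1.00 × 10⁻⁴ s⁻¹)

In this flask my reckoned 0.677% stands against 0.502% of starting material at 8.00 h. The neighbour flask, charged with 6.0 mM of starting material, holds 3.50 mM more partner than starting material. Partner falls there as well, so the half-life is not steady: the slowing constant per mM of charge gives about 0.0399 h with partner as charged and about 0.108 h with partner down to that excess. Even the longer half-life fits 74.1 times into 8.0 h, and 36.8% of partner should remain. That neighbour flask ends with 0% of its starting material and 38% of its partner.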